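**Retrosynthetic overview**

1. Target 19 is the E-ferulate of a guai-1(10)-ene-8,11-diol (guaiane numbering: ring A = cyclopentane C1–C5, ring B = cycloheptene C1, C5–C10, C11 = carbinol carbon). The C8–O ester is cut first (diol 16 + acetyl-protected ferulic acid 17), then the cis C7–H/C8–O pair is traced to syn-hydroboration of a C7=C8 olefin and C11 to an ester (16 ⇐ 15 ⇐ 14).
2. Feature that makes the key step possible: at the olefin level ring B of 14 is a cyclohepta-1,4-diene. The tetrasubstituted C1=C10 bond and the C7=C8 bond are separated only by the methylene C9, and C7 is α to the C11 carboxyl, so C7=C8 is a stabilised-ylide Wittig retron and C1=C10 a ring-closing-metathesis retron.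
3. Key disconnection: both bonds are cut together to ylide 10 (ring A with C1 as exocyclic methylene, plus C6 and C7) and 3-methylbut-3-enal 12 (C8, C9, C10). Forward, one flask joins C7 to C8 (Wittig) and C1 to C10 (metathesis) in a formal [4+3] annulation.
4. Stereochemistry: one carbinol centre is set by CBS reduction of cyclopentenone 3 and relayed by hydroxyl-directed hydrogenation to the cis C4/C5 pair; the carbinol is then oxidised away, and C7/C8 are set together in the hydroboration.
5. Ring order: ring A is bought (1); ring B is closed in the key step.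

Key step: step 9

Remark: the cinnamate double bond is taken as E as drawn, and compounds 1, 2, 11 and 17 are taken as commercial.

**Route**

Step 1
Reactants: 1 2-bromo-3-methylcyclopent-2-en-1-one; 2 (3-ethoxy-3-oxopropyl)zinc bromide
Product: 3 ethyl 3-(2-methyl-5-oxocyclopent-1-en-1-yl)propanoate
Conditions: Pd(OAc)2 (2 mol %), SPhos (4 mol %), THF, 40 °C
Reagents that add atoms: none
Why: Negishi cross-coupling of the α-bromo enone with a functionalised alkylzinc halide joins C5 to C6 and creates no stereocentre.

Step 2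
Reactants: 3 ethyl 3-(2-methyl-5-oxocyclopent-1-en-1-yl)propanoate
Product: 4 ethyl 3-[(5S)-5-hydroxy-2-methylcyclopent-1-en-1-yl]propanoate
Conditions: (R)-2-methyl-CBS-oxazaborolidine (10 mol %), catecholborane, PhMe, –78 °C
Reagents that add atoms: none
Why: Corey–Bakshi–Shibata reduction, in which the catalyst distinguishes the substituted enone carbon (large) from the ring CH2 (small) and should give the (S)-carbinol at C1, the centre from which the others are relayed.

Step 3
Reactants: 4 ethyl 3-[(5S)-5-hydroxy-2-methylcyclopent-1-en-1-yl]propanoate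
Product: 5 ethyl 3-[(1S,2S,5S)-2-hydroxy-5-methylcyclopentyl]propanoate
Conditions: [Ir(cod)(PCy3)(py)]PF6 (5 mol %), H2 (1 atm), CH2Cl2, 25 °C
Reagents that add atoms: none
Why: hydroxyl-directed homogeneous hydrogenation of the tetrasubstituted olefin, in which iridium bound to the C1 hydroxyl delivers both hydrogens to the same face, so H-4 and H-5 end cis to OH and the methyl group and side chain end cis to each other (C4 and C5 set in one event by substrate control).

Step 4
Reactants: 5 ethyl 3-[(1S,2S,5S)-2-hydroxy-5-methylcyclopentyl]propanoate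
Product: 6 ethyl 3-[(1S,2S)-2-methyl-5-oxocyclopentyl]propanoate
Conditions: Dess–Martin periodinane, CH2Cl2, 0 → 25 °C
Reagents that add atoms: none
Why: Dess–Martin oxidation removes the relay carbinol under non-basic conditions that should not epimerise the adjacent cis C5 centre.

Step 5
Reactants: 6 ethyl 3-[(1S,2S)-2-methyl-5-oxocyclopentyl]propanoate
Product: 7 ethyl 3-[(1S,2S)-2-methyl-5-methylidenecyclopentyl]propanoate
Conditions: Zn, CH2Br2, TiCl4, THF/CH2Cl2, 0 → 25 °C
Reagents that add atoms: dibromomethane, BrCBr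
Why: Takai–Lombardo methylenation, a non-basic zinc–titanium carbenoid olefination that spares the ester and the epimerisable C5 centre.

Step 6
Reactants: 7 ethyl 3-[(1S,2S)-2-methyl-5-methylidenecyclopentyl]propanoate
Product: 8 ethyl 2-bromo-3-[(1S,2S)-2-methyl-5-methylidenecyclopentyl]propanoate (mixture of C2 epimers)
Conditions: LDA, THF, –78 °C; then BrCCl2CCl2Br, –78 → –40 °C
Reagents that add atoms: 1,2-dibromo-1,1,2,2-tetrachloroethane, BrC(Cl)(Cl)C(Cl)(Cl)Br
Why: electrophilic α-bromination of the lithium ester enolate, where the new centre at C7 is left uncontrolled because it becomes the ylide carbon.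

Step 7
Reactants: 8 ethyl 2-bromo-3-[(1S,2S)-2-methyl-5-methylidenecyclopentyl]propanoate
Product: 10 ethyl 3-[(1S,2S)-2-methyl-5-methylidenecyclopentyl]-2-(triphenyl-λ5-phosphanylidene)propanoate, via phosphonium bromide 9 (not isolated)
Conditions: PPh3, PhMe, 100 °C; then NaOH (aq), CH2Cl2, 25 °C
Reagents that add atoms: triphenylphosphine, c1ccc(cc1)P(c1ccccc1)c1ccccc1
Why: SN2 quaternisation of triphenylphosphine by the α-bromo ester followed by deprotonation gives the ester-stabilised ylide (standard Wittig reagent synthesis).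

Step 8
Reactants: 11 3-methylbut-3-en-1-ol
Product: 12 3-methylbut-3-enal
Conditions: Dess–Martin periodinane, CH2Cl2, 0 °C; used at once as a solution
Reagents that add atoms: none
Why: Dess–Martin oxidation of the homoallylic alcohol under mild conditions should keep the β,γ-double bond out of conjugation.

Step 9
Reactants: 10 ethyl 3-[(1S,2S)-2-methyl-5-methylidenecyclopentyl]-2-(triphenyl-λ5-phosphanylidene)propanoate; 12 3-methylbut-3-enal
Product: 14 ethyl (3S,3aS)-3,8-dimethyl-1,2,3,3a,4,7-hexahydroazulene-5-carboxylate, via acyclic E-dienoate 13 (not isolated)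
Conditions: PhMe, 50 °C; then second-generation Hoveyda–Grubbs catalyst (10 mol %), 1,4-benzoquinone (20 mol %), PhMe (5 mM), 100 °C, same flask
Reagents that add atoms: none
Why: The ester-stabilised ylide 10 adds to aldehyde 12 and collapses through the oxaphosphetane (loss of Ph3P=O) to the E-trisubstituted enoate 13, which joins C7 to C8 at the olefin level and places C6 and C9 cis on the new double bond; the ruthenium alkylidene then closes ring B by olefin metathesis between the two 1,1-disubstituted olefins (ruthenacyclobutane, loss of ethene) and so forms the tetrasubstituted C1=C10 bond. The closest known reaction type is a Wittig olefination telescoped with ring-closing metathesis, with closures to tetrasubstituted cycloheptenes by second-generation ruthenium catalysts as precedent. Ring B is closed as a seven-membered ring in a formal [4+3] union of the C1/C5/C6/C7 unit with the C8/C9/C10 unit, the Wittig stage being intermolecular and the metathesis stage the ring closure; the only other olefin pairings would give cyclobutenes or cyclopropenes. No stereocentre is created, the controlled element being the geometry of C7=C8. The step needs E selectivity in the olefination (expected from the α-branched stabilised ylide), chemoselectivity of the metathesis for the two terminal olefins over the conjugated trisubstituted ester olefin (its conjugation and substitution make it unreactive) and retention of the allylic C5 centre (1,4-benzoquinone suppresses ruthenium hydride double-bond migration).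

Step 10
Reactants: 14 ethyl (3S,3aS)-3,8-dimethyl-1,2,3,3a,4,7-hexahydroazulene-5-carboxylate
Product: 15 2-[(3S,3aS)-3,8-dimethyl-1,2,3,3a,4,7-hexahydroazulen-5-yl]propan-2-ol
Conditions: MeMgBr, THF, –40 → 0 °C
Reagents that add atoms: methylmagnesium bromide, C[Mg]Br
Why: double 1,2-addition of the Grignard reagent to the conjugated ester builds the tertiary carbinol C11 and creates no stereocentre.

Step 11
Reactants: 15 2-[(3S,3aS)-3,8-dimethyl-1,2,3,3a,4,7-hexahydroazulen-5-yl]propan-2-ol
Product: 16 (3S,3aS,5S,6S)-5-(2-hydroxypropan-2-yl)-3,8-dimethyl-1,2,3,3a,4,5,6,7-octahydroazulen-6-ol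
Conditions: IpcBH2 (from (+)-α-pinene), THF, –25 → 0 °C; then NaOH, H2O2, 0 → 25 °C
Reagents that add atoms: hydrogen peroxide, OO
Why: Brown hydroboration–oxidation, in which the monoalkylborane adds syn across the trisubstituted C7=C8 olefin with boron on the less substituted C8 and oxidation goes with retention, so H-7 and O-8 end cis and the C8 hydroxyl trans to the hydroxyisopropyl group (C7 and C8 set in one event), the face being chosen by the chiral borane (reagent control, (7S,8S) expected from Brown's model for 1-substituted cycloalkenes) and the tetrasubstituted C1=C10 olefin being too hindered to react.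

Step 12
Reactants: 16 (3S,3aS,5S,6S)-5-(2-hydroxypropan-2-yl)-3,8-dimethyl-1,2,3,3a,4,5,6,7-octahydroazulen-6-ol; 17 (2E)-3-(4-acetoxy-3-methoxyphenyl)prop-2-enoic acid
Product: 18 (3S,3aS,5S,6S)-5-(2-hydroxypropan-2-yl)-3,8-dimethyl-1,2,3,3a,4,5,6,7-octahydroazulen-6-yl (2E)-3-(4-acetoxy-3-methoxyphenyl)prop-2-enoate
Conditions: DCC, DMAP (20 mol %), CH2Cl2, 25 °C
Reagents that add atoms: none
Why: Steglich esterification should acylate only the secondary C8 hydroxyl, the tertiary C11 hydroxyl being too hindered.

Step 13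
Reactants: 18 (3S,3aS,5S,6S)-5-(2-hydroxypropan-2-yl)-3,8-dimethyl-1,2,3,3a,4,5,6,7-octahydroazulen-6-yl (2E)-3-(4-acetoxy-3-methoxyphenyl)prop-2-enoate
Product: 19 (3S,3aS,5S,6S)-5-(2-hydroxypropan-2-yl)-3,8-dimethyl-1,2,3,3a,4,5,6,7-octahydroazulen-6-yl (2E)-3-(4-hydroxy-3-methoxyphenyl)prop-2-enoate
Conditions: pyrrolidine, CH2Cl2, 0 °C
Reagents that add atoms: none
Why: chemoselective aminolysis of the aryl acetate, a far better acyl donor than the hindered alkyl cinnamate, frees the phenol.

**Compound list**

1 | 2-bromo-3-methylcyclopent-2-en-1-one | CC1=C(Br)C(=O)CC1 | starting material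
2 | (3-ethoxy-3-oxopropyl)zinc bromide | CCOC(=O)CC[Zn]Br | starting material
3 | ethyl 3-(2-methyl-5-oxocyclopent-1-en-1-yl)propanoate | CCOC(=O)CCC1=C(C)CCC1=O | intermediate
4 | ethyl 3-[(5S)-5-hydroxy-2-methylcyclopent-1-en-1-yl]propanoate | O[C@H]1CCC(C)=C1CCC(=O)OCC | intermediate
5 | ethyl 3-[(1S,2S,5S)-2-hydroxy-5-methylcyclopentyl]propanoate | O[C@H]1CC[C@H](C)[C@@H]1CCC(=O)OCC | intermediate
6 | ethyl 3-[(1S,2S)-2-methyl-5-oxocyclopentyl]propanoate | O=C1CC[C@H](C)[C@@H]1CCC(=O)OCC | intermediate
7 | ethyl 3-[(1S,2S)-2-methyl-5-methylidenecyclopentyl]propanoate | C=C1CC[C@H](C)[C@@H]1CCC(=O)OCC | intermediate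
8 | ethyl 2-bromo-3-[(1S,2S)-2-methyl-5-methylidenecyclopentyl]propanoate (C2 epimers) | C=C1CC[C@H](C)[C@@H]1CC(Br)C(=O)OCC | intermediate
9 | {1-ethoxy-3-[(1S,2S)-2-methyl-5-methylidenecyclopentyl]-1-oxopropan-2-yl}triphenylphosphonium bromide | C=C1CC[C@H](C)[C@@H]1CC([P+](c1ccccc1)(c1ccccc1)c1ccccc1)C(=O)OCC.[Br-] | intermediate
10 | ethyl 3-[(1S,2S)-2-methyl-5-methylidenecyclopentyl]-2-(triphenyl-λ5-phosphanylidene)propanoate | C=C1CC[C@H](C)[C@@H]1CC(=P(c1ccccc1)(c1ccccc1)c1ccccc1)C(=O)OCC | intermediate
11 | 3-methylbut-3-en-1-ol | C=C(C)CCO | starting material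
12 | 3-methylbut-3-enal | C=C(C)CC=O | intermediate
13 | ethyl (2E)-5-methyl-2-{[(1S,2S)-2-methyl-5-methylidenecyclopentyl]methyl}hexa-2,5-dienoate | C=C1CC[C@H](C)[C@@H]1C/C(=C\CC(C)=C)C(=O)OCC | intermediate
14 | ethyl (3S,3aS)-3,8-dimethyl-1,2,3,3a,4,7-hexahydroazulene-5-carboxylate | CCOC(=O)C1=CCC(C)=C2CC[C@H](C)[C@@H]2C1 | intermediate
15 | 2-[(3S,3aS)-3,8-dimethyl-1,2,3,3a,4,7-hexahydroazulen-5-yl]propan-2-ol | CC(C)(O)C1=CCC(C)=C2CC[C@H](C)[C@@H]2C1 | intermediate
16 | (3S,3aS,5S,6S)-5-(2-hydroxypropan-2-yl)-3,8-dimethyl-1,2,3,3a,4,5,6,7-octahydroazulen-6-ol | O[C@H]1CC(C)=C2CC[C@H](C)[C@@H]2C[C@@H]1C(C)(C)O | intermediate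
17 | (2E)-3-(4-acetoxy-3-methoxyphenyl)prop-2-enoic acid | COc1cc(/C=C/C(=O)O)ccc1OC(C)=O | starting material
18 | (3S,3aS,5S,6S)-5-(2-hydroxypropan-2-yl)-3,8-dimethyl-1,2,3,3a,4,5,6,7-octahydroazulen-6-yl (2E)-3-(4-acetoxy-3-methoxyphenyl)prop-2-enoate | COc1cc(/C=C/C(=O)O[C@H]2CC(C)=C3CC[C@H](C)[C@@H]3C[C@@H]2C(C)(C)O)ccc1OC(C)=O | intermediate
19 | (3S,3aS,5S,6S)-5-(2-hydroxypropan-2-yl)-3,8-dimethyl-1,2,3,3a,4,5,6,7-octahydroazulen-6-yl (2E)-3-(4-hydroxy-3-methoxyphenyl)prop-2-enoate | COc1cc(/C=C/C(=O)O[C@H]2CC(C)=C3CC[C@H](C)[C@@H]3C[C@@H]2C(C)(C)O)ccc1O | target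

**Step count**

Total step count: 13. Longest linear sequence: 12 steps (steps 1–7 and 9–13, from 1 to 19).

**Steps most likely to fail, with fallbacks**

1. Step 9 (one-flask Wittig olefination and ring closure). What may go wrong:
   - the basic ylide may shift the β,γ-double bond of 12 into conjugation before olefination;
   - the ring closure to the tetrasubstituted olefin may stall in the presence of phosphorus residues and the conjugated ester, so that double-bond migration or oligomerisation takes over.

   The fallback sets out from 7 and 12 and comes back at 14; it makes the two bonds in separate isolated steps by different chemistry. The lithium enolate of 7 (LDA, THF, –78 °C) is added to 12 in an aldol addition that should outrun enolisation of the aldehyde, to give ethyl 3-hydroxy-5-methyl-2-{[(1S,2S)-2-methyl-5-methylidenecyclopentyl]methyl}hex-5-enoate F1 as a diastereomer mixture. F1, now unconjugated and free of phosphorus by-products, is closed by ring-closing metathesis (second-generation Grubbs catalyst, PhMe, 80–100 °C) to ethyl (3S,3aS)-6-hydroxy-3,8-dimethyl-1,2,3,3a,4,5,6,7-octahydroazulene-5-carboxylate F2. Mesylation (MsCl, Et3N) gives ethyl (3S,3aS)-6-(methanesulfonyloxy)-3,8-dimethyl-1,2,3,3a,4,5,6,7-octahydroazulene-5-carboxylate F3, and E1cB elimination with DBU should convert all diastereomers into 14.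

2. Step 11 (hydroboration). What may go wrong: the chiral borane and the substrate may be mismatched, so that boron is delivered to both faces of C7=C8, or the free tertiary hydroxyl may slow the addition.

   The fallback sets out from 14 and comes back at 16; it places the C8 oxygen by conjugate addition to the ester instead. Copper-catalysed enantioselective β-borylation (CuCl, NaOt-Bu, a chiral Josiphos-type bisphosphine, B2pin2, MeOH, THF) followed by equilibration of the α-centre with NaOEt should give the trans boronate ethyl (3S,3aS,5S,6S)-3,8-dimethyl-6-(4,4,5,5-tetramethyl-1,3,2-dioxaborolan-2-yl)-1,2,3,3a,4,5,6,7-octahydroazulene-5-carboxylate F4. Oxidation with retention (NaBO3, THF/H2O) gives ethyl (3S,3aS,5S,6S)-6-hydroxy-3,8-dimethyl-1,2,3,3a,4,5,6,7-octahydroazulene-5-carboxylate F5, and excess MeMgBr then converts the ester into the tertiary carbinol of 16.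

3. Step 12 (esterification). What may go wrong: acylation of the C8 hydroxyl, which sits next to the carbon bearing the bulky carbinol group, may be slow, so that the activated cinnamic acid rearranges to the N-acylurea or the substrate eliminates.

   The fallback sets out from 16 and comes back at 18; it builds the cinnamate on the molecule. The small acid 2-(diethoxyphosphoryl)acetic acid is coupled first (DCC, DMAP) to give (3S,3aS,5S,6S)-5-(2-hydroxypropan-2-yl)-3,8-dimethyl-1,2,3,3a,4,5,6,7-octahydroazulen-6-yl 2-(diethoxyphosphoryl)acetate F6. A Horner–Wadsworth–Emmons reaction of F6 with 4-acetoxy-3-methoxybenzaldehyde (LiCl, i-Pr2NEt, MeCN) should then give the E-cinnamate 18.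

**Further compounds**

F1 | step 9 | ethyl 3-hydroxy-5-methyl-2-{[(1S,2S)-2-methyl-5-methylidenecyclopentyl]methyl}hex-5-enoate (diastereomer mixture) | C=C1CC[C@H](C)[C@@H]1CC(C(=O)OCC)C(O)CC(C)=C
F2 | step 9 | ethyl (3S,3aS)-6-hydroxy-3,8-dimethyl-1,2,3,3a,4,5,6,7-octahydroazulene-5-carboxylate (diastereomer mixture at C5 and C6) | OC1CC(C)=C2CC[C@H](C)[C@@H]2CC1C(=O)OCC
F3 | step 9 | ethyl (3S,3aS)-6-(methanesulfonyloxy)-3,8-dimethyl-1,2,3,3a,4,5,6,7-octahydroazulene-5-carboxylate (diastereomer mixture at C5 and C6) | CS(=O)(=O)OC1CC(C)=C2CC[C@H](C)[C@@H]2CC1C(=O)OCC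
F4 | step 11 | ethyl (3S,3aS,5S,6S)-3,8-dimethyl-6-(4,4,5,5-tetramethyl-1,3,2-dioxaborolan-2-yl)-1,2,3,3a,4,5,6,7-octahydroazulene-5-carboxylate | B1(OC(C)(C)C(C)(C)O1)[C@H]1CC(C)=C2CC[C@H](C)[C@@H]2C[C@@H]1C(=O)OCC
F5 | step 11 | ethyl (3S,3aS,5S,6S)-6-hydroxy-3,8-dimethyl-1,2,3,3a,4,5,6,7-octahydroazulene-5-carboxylate | O[C@H]1CC(C)=C2CC[C@H](C)[C@@H]2C[C@@H]1C(=O)OCC
F6 | step 12 | (3S,3aS,5S,6S)-5-(2-hydroxypropan-2-yl)-3,8-dimethyl-1,2,3,3a,4,5,6,7-octahydroazulen-6-yl 2-(diethoxyphosphoryl)acetate | CCOP(=O)(OCC)CC(=O)O[C@H]1CC(C)=C2CC[C@H](C)[C@@H]2C[C@@H]1C(C)(C)O
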